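## Structural features

Atom labels used throughout: ring C1'–C6' (C1' carbinol, C2'=C3', C4' ketone, C5' methylene, C6' quaternary), C7' the methyl on C2', C8' the oxygenated methylene and C9' the methyl on C6'; side chain C1 (carboxyl) to C5 (on C1') with methyl C6 on C3; acyl unit C1'' (ester carbonyl) to C5'' (free carboxyl) with stereocentre C3''.

The target has one carbocycle, a 4-hydroxycyclohex-2-enone, which carries at C1' a tertiary hydroxyl and a (2Z,4E)-3-methylpenta-2,4-dienoic acid chain, and at C6' a methyl group and an acyloxymethyl group. O8' is esterified by one carboxyl of 3-hydroxy-3-methylglutaric acid, so C3'' is a stereocentre only because its two CH2CO arms end differently (alkyl ester against free acid). C1' (R) and C6' (S) are adjacent and fully substituted; C6' is stereogenic only through CH3 against CH2O, and C8' is trans to the C1' hydroxyl, that is cis to the side chain, while C3'' (R) is remote from both. Fragile groups are the 2Z alkene, the tertiary doubly allylic alcohol, the β-hydroxy diester and above all the O8' ester: a free C8' hydroxyl adds to C2' of the enone (oxa-Michael closure), so C8'–OH must never be free while the C2'=C3'–C4'=O unit exists. The real difficulty is the C1'/C6' pair, whose relative configuration is opposite to what hydroxyl-directed delivery to C6' would give and whose absolute configuration has nothing nearby to be relayed from. The key step exploits that the ring carries oxygen at C1' and C4' (para) with C2'=C3' between them and a carbon (C5) on C1'. The unit O4'–C4'–C3'=C2'(C7')–C1'(O)–C5, with C5 at the carboxyl level and bonded to O4', is 3-hydroxy-4-methyl-2-pyrone, and C5'–C6'(C9')(C8') is methacrolein. Because C5 and C8' are cis, they can be tied as a γ-lactone, which lets the cycloadduct prove and sort its own configuration.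

## Logic of the disconnections

25 to 24: the C4' carbonyl is taken back to the C4' secondary allylic alcohol. The enone is made last because only then is it certain that it never coexists with a free C8' hydroxyl or with basic fluoride. The forward step must oxidise one secondary allylic alcohol next to two tertiary alcohols and two free acids.

24 to 23: three O–Si based bonds are cut (the C4' silyl ether and the two 2-(trimethylsilyl)ethyl esters at C1 and C5''). One reagent removes all three without hydrolysis, so the O8' alkyl ester is not at risk. The forward step needs fluoride that leaves the β-hydroxy diester intact.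

23 to 19 + 22: the C4–C3 bond is cut. The 2Z geometry is stored in a four-carbon iodide and the 4E geometry arises from syn β-hydride elimination, so the chain on the ring shrinks to a vinyl group. The forward step must insert at a vinyl group flanked by two fully substituted carbons and keep the Z geometry.

19 to 12 + 18: the O8'–C1'' ester bond is cut. This makes the route convergent and lets C3'' be set on a small prochiral diester. The forward step must acylate a neopentyl primary alcohol in the presence of two tertiary alcohols.

12 to 11 to 10: the C5=C4 bond is cut to a C5 aldehyde held as a lactol with O8', and this is taken back to the γ-lactone. The lactone ties C5 and C8' on one face and keeps O8' masked until the chain carbon is in place. The forward steps need a clean partial reduction and olefination of a hindered lactol.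

10 to 9 to 8 to 7: the C4' silyl ether is removed on paper, the acyl group C5 is moved back from O8' to O4', and C8' is raised to the aldehyde. This reveals a 2-oxabicyclo[2.2.2]octene lactone in which C5 bridges C1' and O4'. The forward acyl transfer is possible only if C8' lies on the lactone side.

7 to 5 + 6 (key disconnection): the C1'–C6' and C4'–C5' bonds are cut. In one sentence the route is an amine-catalysed enantioselective [4+2] cycloaddition of 5 with 6 to the bridged lactone 7. It closes the carbocycle, joins the two fully substituted carbons, sets C1' and C6' together and places O1', O4', C5 and C8' at useful oxidation levels. The precursors are a flat achiral heteroarene and a four-carbon enal. The forward step needs face selectivity on 5 and the formyl group on the lactone side.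

5 to 4 to 3 to 2 to 1: the pyrone O1–C6 bond and the C5=C6 unsaturation are traced to a furan-2-carboxylate by oxidative dearomatisation and ring expansion. The forward steps must turn a 2,5-dioxygenated oxolane ester into the six-membered enol lactone and not back into the furan.

18 to 17 to 16 to 15 to 14 to 13: the two ester groups are exchanged so that the arm hydrolysed by the enzyme stays free for O8' and the other arm carries a fluoride-labile ester. C3'' comes from enzymatic desymmetrisation of 13. The forward steps need orthogonality between methyl, tert-butyl and 2-(trimethylsilyl)ethyl esters.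

22 to 21 to 20: the ester C–O bond and the C3–I bond are cut, back to a four-carbon ynoic acid. The forward hydroiodination must give the Z iodide.

## Other disconnections considered

Alternative 1: Cut C1'–C5 (the first plan that comes to mind). The forward key step is 1,2-addition of a side-chain acetylide to the C1' carbonyl of the enantiopure C6'-substituted dione monoketal A1, giving the propargylic alcohol A2, followed by alkyne reduction and oxidation-level changes. The chosen plan is preferred because A1 needs its own asymmetric construction of the C6' quaternary centre, and C1' is then set in a second, unrelated event. In that event the nucleophile must tell apart the faces of a ketone whose neighbouring carbon differs only in CH3 against CH2OSi. Nothing in the mechanism enforces the required trans relation of O1' and C8'.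

Alternative 2: Cut C6'–C8' on the achiral cross-conjugated dienone A3, which is available by phenol oxidative dearomatisation chemistry. The forward key step is a desymmetrising conjugate addition of a one-carbon unit to one of the two enantiotopic β-carbons. The only dependable way to bring a carbon to this β,β-disubstituted position is delivery from the tertiary hydroxyl, for example a silicon-tethered radical cyclisation to the cis-fused oxasilolane A4. That places the new carbon cis to O1', which is the C9' series and the wrong epimer. An untethered addition anti to O1' would have to select enantiotopic arm and face and build a quaternary centre at once.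

Alternative 3: Cut C1'–C6' in an open chain. The forward key step is an Ireland–Claisen rearrangement of the α-alkoxy ester A5 through a chelated ketene acetal to the acid A6, with the Z alkene geometry encoding CH3 against CH2O; ring closure would follow by metathesis. The chair transition state controls the relative configuration well. The absolute configuration has no source, because a primary allylic ester has no stereocentre to transfer. A6 lacks C3' and C4', carries two nearly identical vinyl groups that must be told apart, and needs at least six further steps to reach the stage that the chosen key step reaches in one.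

Key step: step 4

Assumption 1: the cupreidine-derived catalyst of step 4 is taken to attack the face of 5 that leads to the (1S,4R,8R) adduct 7; if the sense is opposite, the quasi-enantiomeric cupreine ether is used with no other change.

Assumption 2: pig liver esterase is taken to give the (3S) half ester 14 from 13, as generally accepted for this substrate; the acid arm of 14 is the arm that ends on O8'.

## Steps

Step 1
Reactants: 1 methyl 3-methylfuran-2-carboxylate
Product: 2 methyl 2,5-dimethoxy-3-methyl-2,5-dihydrofuran-2-carboxylate (mixture of diastereomers)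
Conditions: MeOH, NH4Br, undivided cell, graphite anode, constant current, −10 °C
Reagents that add atoms: methanol, CO
Why: Anodic 2,5-dimethoxylation (oxidative dearomatisation) of the furan: bromide-mediated two-electron oxidation with methanol adding at C2 and C5, a standard reaction of 2-furoates; both new stereocentres are destroyed in step 3.

Step 2
Reactants: 2 methyl 2,5-dimethoxy-3-methyl-2,5-dihydrofuran-2-carboxylate
Product: 3 methyl 2,5-dimethoxy-3-methyloxolane-2-carboxylate (mixture of diastereomers)
Conditions: H2 (3 bar), 5% Rh/Al2O3, MeOH, rt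
Reagents that add atoms: none
Why: Catalytic hydrogenation of the ring alkene; Rh/Al2O3 is chosen because it saturates allylic acetals with little C–O hydrogenolysis, and the stereocentres formed are destroyed in step 3.

Step 3
Reactants: 3 methyl 2,5-dimethoxy-3-methyloxolane-2-carboxylate
Product: 5 3-hydroxy-4-methyl-2H-pyran-2-one, via 3-methyl-2,5-dioxopentanoic acid 4 (not isolated)
Conditions: 0.5 M aq. H2SO4, 90 °C
Reagents that add atoms: water, O
Why: Acid hydrolysis of ketal, acetal and ester gives 4, whose carboxyl group adds to the aldehyde; dehydration of the lactol and enolisation of the 2,3-dione should give the pyrone, a furan-to-pyrone ring expansion of the type that gives the parent 3-hydroxy-2-pyrone from a 2-furoate.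

Step 4
Reactants: 5 3-hydroxy-4-methyl-2H-pyran-2-one; 6 2-methylprop-2-enal (methacrolein)
Product: 7 (1S,4R,8R)-4-hydroxy-5,8-dimethyl-3-oxo-2-oxabicyclo[2.2.2]oct-5-ene-8-carbaldehyde
Conditions: 6 (3 equiv), 9-O-(9-phenanthryl)cupreidine (10 mol%), EtOAc, 0 °C → rt
Reagents that add atoms: none
Why: The quinuclidine nitrogen of the catalyst deprotonates the 3-OH of 5, and the resulting 3-oxido-2-pyrone, a very electron-rich diene, adds to 6 in a base-catalysed Diels–Alder reaction that is asynchronous to the point of a vinylogous Michael addition followed by aldol ring closure. The closest known reaction type is the cinchona-base-catalysed [4+2] cycloaddition of 3-hydroxy-2-pyrones with electron-poor alkenes, including α-substituted ones that create a quaternary carbon next to the carbinol bridgehead. Regiochemistry follows polarity: pyrone C6 (future C4') is the nucleophilic terminus and bonds to the β-CH2 of 6 (C5'), and the enolate α-carbon (C6') then attacks the C3 carbonyl (C1'), so the bond between the two fully substituted carbons is made intramolecularly. One ring is closed, the carbocycle C1'–C6', by [4+2] cycloaddition (in the stepwise limit a 6-exo-trig aldol closure onto the activated α-keto lactone carbonyl); the lactone bridge is inherited from 5. C4 and C1 of 7 (C1' and C4') are fixed relative to each other by the bicycle and in the absolute sense by the catalyst, which holds the oxido-pyrone as an ion pair and shields one of its faces. C8 (C6') is set by the exo orientation of the formyl group: the 6'-OH of the catalyst hydrogen-bonds the aldehyde while the quinuclidinium sits at the oxido/lactone edge, so the formyl group ends on the lactone side and the α-methyl group on the alkene side, as is usual for α-substituted acroleins. The step therefore needs face selectivity and exo selectivity; the first is catalyst-controlled, and the second is checked by step 5, because only the exo adduct can pass its lactone to O8'.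

Step 5
Reactants: 7 (1S,4R,8R)-4-hydroxy-5,8-dimethyl-3-oxo-2-oxabicyclo[2.2.2]oct-5-ene-8-carbaldehyde
Product: 9 (3aS,5S,7aR)-5,7a-dihydroxy-3a,7-dimethyl-3a,4,5,7a-tetrahydro-2-benzofuran-1(3H)-one, via hydroxymethyl bridged lactone 8 (not isolated)
Conditions: NaBH4 (1.0 equiv), MeOH, −40 °C; then Et3N (0.2 equiv), rt
Reagents that add atoms: none
Why: Chemoselective borohydride reduction of the aldehyde gives 8, whose primary hydroxyl lies over the lactone carbonyl; base-catalysed translactonisation to the strain-free cis-fused γ-lactone frees O4' without touching a stereocentre, and the C8 epimer cannot undergo this acyl transfer, so the step also purifies.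

Step 6
Reactants: 9 (3aS,5S,7aR)-5,7a-dihydroxy-3a,7-dimethyl-3a,4,5,7a-tetrahydro-2-benzofuran-1(3H)-one
Product: 10 (3aS,5S,7aR)-5-{[tert-butyl(dimethyl)silyl]oxy}-7a-hydroxy-3a,7-dimethyl-3a,4,5,7a-tetrahydro-2-benzofuran-1(3H)-one
Conditions: TBSCl (1.2 equiv), imidazole, DMF, 0 °C → rt
Reagents that add atoms: tert-butyl(chloro)dimethylsilane, CC(C)(C)[Si](C)(C)Cl
Why: Silylation of the secondary allylic alcohol; the tertiary α-hydroxy lactone hydroxyl is too hindered to react, and the protection keeps C4' at the alcohol level so that no enone exists while C8'–OH is free later.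

Step 7
Reactants: 10 (3aS,5S,7aR)-5-{[tert-butyl(dimethyl)silyl]oxy}-7a-hydroxy-3a,7-dimethyl-3a,4,5,7a-tetrahydro-2-benzofuran-1(3H)-one
Product: 11 (3aS,5S,7aR)-5-{[tert-butyl(dimethyl)silyl]oxy}-3a,7-dimethyl-1,3,3a,4,5,7a-hexahydro-2-benzofuran-1,7a-diol (both C1 anomers)
Conditions: i-Bu2AlH (2.5 equiv), CH2Cl2, −78 °C; aq. Rochelle salt
Reagents that add atoms: none
Why: Partial reduction of the γ-lactone to the lactol; the first equivalent of hydride is consumed by the tertiary hydroxyl and the tetrahedral aluminium acetal is stable at −78 °C, so C5 stops at the aldehyde level while still tied to O8'.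

Step 8
Reactants: 11 (3aS,5S,7aR)-5-{[tert-butyl(dimethyl)silyl]oxy}-3a,7-dimethyl-1,3,3a,4,5,7a-hexahydro-2-benzofuran-1,7a-diol
Product: 12 (1R,4S,6S)-4-{[tert-butyl(dimethyl)silyl]oxy}-1-ethenyl-6-(hydroxymethyl)-2,6-dimethylcyclohex-2-en-1-ol
Conditions: Ph3PCH3Br (4 equiv), KOtBu (3.8 equiv), THF, 0 °C → 40 °C
Reagents that add atoms: methyltriphenylphosphonium bromide, C[P+](c1ccccc1)(c1ccccc1)c1ccccc1.[Br-]
Why: Wittig methylenation of the lactol, which reacts through ring–chain tautomerism under the basic conditions; the small non-stabilised ylide should reach the neopentyl carbonyl, and C8'–OH is released with C5=C4 in place and no stereocentre touched.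

Step 9
Reactants: 13 dimethyl 3-hydroxy-3-methylpentanedioate
Product: 14 (3S)-3-hydroxy-5-methoxy-3-methyl-5-oxopentanoic acid
Conditions: pig liver esterase, 0.1 M phosphate buffer pH 8 (pH-stat, 1 M NaOH), rt; then HCl to pH 2
Reagents that add atoms: water, O
Why: Enzymatic desymmetrisation: the esterase hydrolyses one enantiotopic ester group of the prochiral diester and stops at the half ester, which sets C3''; this is a known reaction of exactly this substrate.

Step 10
Reactants: 14 (3S)-3-hydroxy-5-methoxy-3-methyl-5-oxopentanoic acid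
Product: 15 1-tert-butyl 5-methyl (3R)-3-hydroxy-3-methylpentanedioate
Conditions: tert-butyl 2,2,2-trichloroacetimidate (2 equiv), CH2Cl2/cyclohexane, rt
Reagents that add atoms: tert-butyl 2,2,2-trichloroacetimidate, CC(C)(C)OC(=N)C(Cl)(Cl)Cl
Why: Esterification of the free acid by the imidate (protonation, then capture of the tert-butyl cation by the carboxylate) without added acid, so the tertiary alcohol is not etherified; the descriptor changes only through priorities.

Step 11
Reactants: 15 1-tert-butyl 5-methyl (3R)-3-hydroxy-3-methylpentanedioate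
Product: 16 (3R)-5-tert-butoxy-3-hydroxy-3-methyl-5-oxopentanoic acid
Conditions: LiOH (1.1 equiv), THF/H2O 3:1, 0 °C; then 1 M HCl to pH 3
Reagents that add atoms: lithium hydroxide, [Li+].[OH-]
Why: Saponification of the methyl ester; the tert-butyl ester resists acyl attack by hydroxide, so the two arms exchange roles without touching C3''.

Step 12
Reactants: 16 (3R)-5-tert-butoxy-3-hydroxy-3-methyl-5-oxopentanoic acid
Product: 17 1-tert-butyl 5-[2-(trimethylsilyl)ethyl] (3R)-3-hydroxy-3-methylpentanedioate
Conditions: Me3SiCH2CH2OH, EDC·HCl, DMAP (cat.), CH2Cl2, 0 °C → rt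
Reagents that add atoms: 2-(trimethylsilyl)ethanol, C[Si](C)(C)CCO
Why: Steglich (carbodiimide) esterification of the free acid with a primary alcohol; the tertiary β-hydroxyl does not compete.

Step 13
Reactants: 17 1-tert-butyl 5-[2-(trimethylsilyl)ethyl] (3R)-3-hydroxy-3-methylpentanedioate
Product: 18 (3S)-3-hydroxy-3-methyl-5-oxo-5-[2-(trimethylsilyl)ethoxy]pentanoic acid
Conditions: TFA/CH2Cl2 1:4, 0 °C
Reagents that add atoms: none
Why: Acidolysis of the tert-butyl ester with loss of isobutene; the 2-(trimethylsilyl)ethyl ester should survive brief cold acid, and the arm freed is the one that the enzyme freed in step 9.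

Step 14
Reactants: 12 (1R,4S,6S)-4-{[tert-butyl(dimethyl)silyl]oxy}-1-ethenyl-6-(hydroxymethyl)-2,6-dimethylcyclohex-2-en-1-ol; 18 (3S)-3-hydroxy-3-methyl-5-oxo-5-[2-(trimethylsilyl)ethoxy]pentanoic acid
Product: 19 1-{[(1S,2R,5S)-5-{[tert-butyl(dimethyl)silyl]oxy}-2-ethenyl-2-hydroxy-1,3-dimethylcyclohex-3-en-1-yl]methyl} 5-[2-(trimethylsilyl)ethyl] (3S)-3-hydroxy-3-methylpentanedioate
Conditions: EDC·HCl (1.5 equiv), DMAP (0.5 equiv), CH2Cl2, 0 °C → rt
Reagents that add atoms: none
Why: Steglich esterification of the only primary alcohol; both tertiary alcohols are far less reactive, and the fragment union brings C3'' in already set, with O8' acylated before any enone exists.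

Step 15
Reactants: 20 but-2-ynoic acid
Product: 21 (2Z)-3-iodobut-2-enoic acid
Conditions: NaI, AcOH, 110 °C
Reagents that add atoms: sodium iodide, [Na+].[I-]
Why: Hydroiodination of the ynoic acid (conjugate addition of iodide, then protonation) gives the Z iodide under thermodynamic control, which fixes the future C2=C3 geometry.

Step 16
Reactants: 21 (2Z)-3-iodobut-2-enoic acid
Product: 22 2-(trimethylsilyl)ethyl (2Z)-3-iodobut-2-enoate
Conditions: Me3SiCH2CH2OH, EDC·HCl, DMAP (5 mol%), CH2Cl2, 0 °C
Reagents that add atoms: 2-(trimethylsilyl)ethanol, C[Si](C)(C)CCO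
Why: Steglich esterification with only catalytic DMAP at low temperature, to avoid addition–elimination at the β-iodo enoate; the Z geometry is retained.

Step 17
Reactants: 19 1-{[(1S,2R,5S)-5-{[tert-butyl(dimethyl)silyl]oxy}-2-ethenyl-2-hydroxy-1,3-dimethylcyclohex-3-en-1-yl]methyl} 5-[2-(trimethylsilyl)ethyl] (3S)-3-hydroxy-3-methylpentanedioate; 22 2-(trimethylsilyl)ethyl (2Z)-3-iodobut-2-enoate
Product: 23 1-{[(1S,2R,5S)-5-{[tert-butyl(dimethyl)silyl]oxy}-2-hydroxy-1,3-dimethyl-2-{(1E,3Z)-3-methyl-5-oxo-5-[2-(trimethylsilyl)ethoxy]penta-1,3-dien-1-yl}cyclohex-3-en-1-yl]methyl} 5-[2-(trimethylsilyl)ethyl] (3S)-3-hydroxy-3-methylpentanedioate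
Conditions: 22 (1.5 equiv), Pd(OAc)2 (10 mol%), Bu4NCl, NaHCO3, DMF, 50 °C, dark
Reagents that add atoms: none
Why: Heck reaction under ligand-free phase-transfer conditions: oxidative addition of the vinyl iodide with retention, insertion of the terminal alkene with palladium on C5, and syn β-hydride elimination give the 4E alkene; C1' has no hydrogen, so no migration toward the carbinol is possible, and the 2Z geometry is carried over from 22.

Step 18
Reactants: 23 1-{[(1S,2R,5S)-5-{[tert-butyl(dimethyl)silyl]oxy}-2-hydroxy-1,3-dimethyl-2-{(1E,3Z)-3-methyl-5-oxo-5-[2-(trimethylsilyl)ethoxy]penta-1,3-dien-1-yl}cyclohex-3-en-1-yl]methyl} 5-[2-(trimethylsilyl)ethyl] (3S)-3-hydroxy-3-methylpentanedioate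
Product: 24 (2Z,4E)-5-[(1R,4S,6S)-6-({[(3R)-4-carboxy-3-hydroxy-3-methylbutanoyl]oxy}methyl)-1,4-dihydroxy-2,6-dimethylcyclohex-2-en-1-yl]-3-methylpenta-2,4-dienoic acid
Conditions: Bu4NF (5 equiv), THF, 0 °C → rt; then aq. HCl to pH 3
Reagents that add atoms: none
Why: Fluoride removes all three silicon-based groups at once, the silyl ether by attack at silicon and the two 2-(trimethylsilyl)ethyl esters by β-elimination with loss of ethene; the conditions are non-hydrolytic, so the O8' alkyl ester stays, and without an enone a transient acyl shift to O1' cannot be trapped by oxa-Michael closure; C3'' becomes R only through the change of priorities.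

Step 19
Reactants: 24 (2Z,4E)-5-[(1R,4S,6S)-6-({[(3R)-4-carboxy-3-hydroxy-3-methylbutanoyl]oxy}methyl)-1,4-dihydroxy-2,6-dimethylcyclohex-2-en-1-yl]-3-methylpenta-2,4-dienoic acid
Product: 25 (2Z,4E)-5-[(1R,6S)-6-({[(3R)-4-carboxy-3-hydroxy-3-methylbutanoyl]oxy}methyl)-1-hydroxy-2,6-dimethyl-4-oxocyclohex-2-en-1-yl]-3-methylpenta-2,4-dienoic acid (CNP0183058.1)
Conditions: MnO2 (activated, 20 equiv), acetone, rt, dark
Reagents that add atoms: none
Why: Allylic oxidation of the only oxidisable alcohol, the secondary allylic C4'–OH, with MnO2 under neutral heterogeneous conditions; the tertiary alcohols, the dienoic acid and the esters are inert, the enone appears only when O8' is acylated, and filtration leaves no acidic by-product next to the diacid.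

## Compound list

1 | methyl 3-methylfuran-2-carboxylate | COC(=O)c1occc1C | starting material
2 | methyl 2,5-dimethoxy-3-methyl-2,5-dihydrofuran-2-carboxylate (diastereomer mixture) | COC(=O)C1(OC)OC(OC)C=C1C | intermediate
3 | methyl 2,5-dimethoxy-3-methyloxolane-2-carboxylate (diastereomer mixture) | COC(=O)C1(OC)OC(OC)CC1C | intermediate
4 | 3-methyl-2,5-dioxopentanoic acid | CC(CC=O)C(=O)C(=O)O | intermediate (not isolated)
5 | 3-hydroxy-4-methyl-2H-pyran-2-one | CC1=C(O)C(=O)OC=C1 | intermediate
6 | 2-methylprop-2-enal | CC(=C)C=O | starting material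
7 | (1S,4R,8R)-4-hydroxy-5,8-dimethyl-3-oxo-2-oxabicyclo[2.2.2]oct-5-ene-8-carbaldehyde | O=C1O[C@@H]2C=C(C)[C@@]1(O)[C@](C)(C=O)C2 | intermediate
8 | (1S,4R,8S)-4-hydroxy-8-(hydroxymethyl)-5,8-dimethyl-2-oxabicyclo[2.2.2]oct-5-en-3-one | O=C1O[C@@H]2C=C(C)[C@@]1(O)[C@](C)(CO)C2 | intermediate (not isolated)
9 | (3aS,5S,7aR)-5,7a-dihydroxy-3a,7-dimethyl-3a,4,5,7a-tetrahydro-2-benzofuran-1(3H)-one | O=C1OC[C@]2(C)C[C@H](O)C=C(C)[C@]12O | intermediate
10 | (3aS,5S,7aR)-5-{[tert-butyl(dimethyl)silyl]oxy}-7a-hydroxy-3a,7-dimethyl-3a,4,5,7a-tetrahydro-2-benzofuran-1(3H)-one | O=C1OC[C@]2(C)C[C@H](O[Si](C)(C)C(C)(C)C)C=C(C)[C@]12O | intermediate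
11 | (3aS,5S,7aR)-5-{[tert-butyl(dimethyl)silyl]oxy}-3a,7-dimethyl-1,3,3a,4,5,7a-hexahydro-2-benzofuran-1,7a-diol (both C1 anomers) | OC1OC[C@]2(C)C[C@H](O[Si](C)(C)C(C)(C)C)C=C(C)[C@]12O | intermediate
12 | (1R,4S,6S)-4-{[tert-butyl(dimethyl)silyl]oxy}-1-ethenyl-6-(hydroxymethyl)-2,6-dimethylcyclohex-2-en-1-ol | CC1=C[C@@H](O[Si](C)(C)C(C)(C)C)C[C@@](C)(CO)[C@@]1(O)C=C | intermediate
13 | dimethyl 3-hydroxy-3-methylpentanedioate | COC(=O)CC(C)(O)CC(=O)OC | starting material
14 | (3S)-3-hydroxy-5-methoxy-3-methyl-5-oxopentanoic acid | OC(=O)C[C@](C)(O)CC(=O)OC | intermediate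
15 | 1-tert-butyl 5-methyl (3R)-3-hydroxy-3-methylpentanedioate | CC(C)(C)OC(=O)C[C@](C)(O)CC(=O)OC | intermediate
16 | (3R)-5-tert-butoxy-3-hydroxy-3-methyl-5-oxopentanoic acid | CC(C)(C)OC(=O)C[C@](C)(O)CC(=O)O | intermediate
17 | 1-tert-butyl 5-[2-(trimethylsilyl)ethyl] (3R)-3-hydroxy-3-methylpentanedioate | CC(C)(C)OC(=O)C[C@](C)(O)CC(=O)OCC[Si](C)(C)C | intermediate
18 | (3S)-3-hydroxy-3-methyl-5-oxo-5-[2-(trimethylsilyl)ethoxy]pentanoic acid | OC(=O)C[C@](C)(O)CC(=O)OCC[Si](C)(C)C | intermediate
19 | 1-{[(1S,2R,5S)-5-{[tert-butyl(dimethyl)silyl]oxy}-2-ethenyl-2-hydroxy-1,3-dimethylcyclohex-3-en-1-yl]methyl} 5-[2-(trimethylsilyl)ethyl] (3S)-3-hydroxy-3-methylpentanedioate | CC1=C[C@@H](O[Si](C)(C)C(C)(C)C)C[C@@](C)(COC(=O)C[C@](C)(O)CC(=O)OCC[Si](C)(C)C)[C@@]1(O)C=C | intermediate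
20 | but-2-ynoic acid | CC#CC(=O)O | starting material
21 | (2Z)-3-iodobut-2-enoic acid | C/C(I)=C/C(=O)O | intermediate
22 | 2-(trimethylsilyl)ethyl (2Z)-3-iodobut-2-enoate | C/C(I)=C/C(=O)OCC[Si](C)(C)C | intermediate
23 | 1-{[(1S,2R,5S)-5-{[tert-butyl(dimethyl)silyl]oxy}-2-hydroxy-1,3-dimethyl-2-{(1E,3Z)-3-methyl-5-oxo-5-[2-(trimethylsilyl)ethoxy]penta-1,3-dien-1-yl}cyclohex-3-en-1-yl]methyl} 5-[2-(trimethylsilyl)ethyl] (3S)-3-hydroxy-3-methylpentanedioate | CC1=C[C@@H](O[Si](C)(C)C(C)(C)C)C[C@@](C)(COC(=O)C[C@](C)(O)CC(=O)OCC[Si](C)(C)C)[C@@]1(O)/C=C/C(C)=C\C(=O)OCC[Si](C)(C)C | intermediate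
24 | (2Z,4E)-5-[(1R,4S,6S)-6-({[(3R)-4-carboxy-3-hydroxy-3-methylbutanoyl]oxy}methyl)-1,4-dihydroxy-2,6-dimethylcyclohex-2-en-1-yl]-3-methylpenta-2,4-dienoic acid | CC1=C[C@@H](O)C[C@@](C)(COC(=O)C[C@](C)(O)CC(=O)O)[C@@]1(O)/C=C/C(C)=C\C(=O)O | intermediate
25 | (2Z,4E)-5-[(1R,6S)-6-({[(3R)-4-carboxy-3-hydroxy-3-methylbutanoyl]oxy}methyl)-1-hydroxy-2,6-dimethyl-4-oxocyclohex-2-en-1-yl]-3-methylpenta-2,4-dienoic acid | CC1=CC(=O)C[C@@](C)(COC(=O)C[C@](C)(O)CC(=O)O)[C@@]1(O)/C=C/C(C)=C\C(=O)O | target

## Step count and least certain steps

Total step count: 19. Longest linear sequence: 12 (steps 1–8, 14, 17, 18, 19).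

Step 4 (key step). The most likely failure is ring closure with the formyl group on the alkene side, that is loss of exo control at C8 of 7, because for an α-branched enal secondary overlap and the catalyst's hydrogen bond pull in opposite directions. A second risk is arrest after the first C–C bond, because the closure must join two fully substituted carbons. A wrong facial sense would only call for the quasi-enantiomeric catalyst. The fallback sets out from 5 and comes back at 9, and it exchanges the roles of the two groups on the α-carbon of the dienophile. Commercial 2-methylidenepropane-1,3-diol is monosilylated to 2-({[tert-butyl(dimethyl)silyl]oxy}methyl)prop-2-en-1-ol F1 and oxidised with MnO2 to 2-({[tert-butyl(dimethyl)silyl]oxy}methyl)prop-2-enal F2. Cycloaddition of 5 with F2 under the same catalysis, now with the formyl group on the alkene side, should give the aldehyde (1S,4R,8R)-8-({[tert-butyl(dimethyl)silyl]oxy}methyl)-4-hydroxy-5-methyl-3-oxo-2-oxabicyclo[2.2.2]oct-5-ene-8-carbaldehyde F3, in which the silyloxymethyl group lies on the lactone side. The formyl group is reduced to methyl through the tosylhydrazone F4 (TsNHNH2, then catecholborane and NaOAc) to give the silyl ether (1S,4R,8S)-8-({[tert-butyl(dimethyl)silyl]oxy}methyl)-4-hydroxy-5,8-dimethyl-2-oxabicyclo[2.2.2]oct-5-en-3-one F5. Bu4NF then frees the alcohol 8, which closes to 9 as in step 5.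

Step 3. The most likely failure is dehydrative re-closure of 4 to the furan acid (Paal–Knorr pathway) and self-condensation of the 1,4-dicarbonyl acid in hot acid, in place of lactol formation and dehydration. The fallback sets out from 3 and comes back at 5, and it replaces acid-catalysed dehydration by base-induced elimination on an acetylated lactone. Compound 3 is saponified (LiOH) to 2,5-dimethoxy-3-methyloxolane-2-carboxylic acid F6. The acetals are hydrolysed at room temperature (0.1 M HCl) and the crude lactol acid is acetylated (Ac2O, pyridine) to 4-methyl-2-oxo-5,6-dihydro-2H-pyran-3,6-diyl diacetate F7. DBU eliminates acetic acid across C5–C6 to give 4-methyl-2-oxo-2H-pyran-3-yl acetate F8, and methanolysis (K2CO3, MeOH) gives 5.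

Step 8. The most likely failure is that the lactol stays closed or that, once it opens, the α-alkoxido aldehyde undergoes base-induced α-ketol rearrangement faster than the ylide adds at the neopentyl carbonyl. The fallback sets out from 11 and comes back at 12 by Peterson olefination. CeCl3-promoted addition of Me3SiCH2Li, a smaller and less basic carbon nucleophile, to 11 gives the β-hydroxysilane (1R,4S,6S)-4-{[tert-butyl(dimethyl)silyl]oxy}-6-(hydroxymethyl)-1-[1-hydroxy-2-(trimethylsilyl)ethyl]-2,6-dimethylcyclohex-2-en-1-ol F9, and KH-induced syn elimination gives 12.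

Step 17. The most likely failure is slow migratory insertion at a vinyl group flanked by two fully substituted carbons, which leaves time for reduction of 22 and for Z to E isomerisation at C2=C3 through re-addition of palladium hydride. The fallback sets out from 11 and comes back at 23 by Stille coupling. Compound 11 is treated with dimethyl (1-diazo-2-oxopropyl)phosphonate and K2CO3 in MeOH (Ohira–Bestmann reaction) to give the alkyne (1R,4S,6S)-4-{[tert-butyl(dimethyl)silyl]oxy}-1-ethynyl-6-(hydroxymethyl)-2,6-dimethylcyclohex-2-en-1-ol F10. Esterification with 18 as in step 14 gives the alkynyl diester F11. Hydrostannation with Bu3SnH and PdCl2(PPh3)2 gives the (E)-vinylstannane F12, and Stille coupling with 22 (Pd2(dba)3, AsPh3, CuI, DMF, rt) gives 23 with both alkene geometries set beforehand.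

Step 19. The most likely failure is retention of the polar diacid on the oxidant surface together with slow oxidation, that is poor mass recovery and not poor selectivity. The fallback sets out from 23 and comes back at 25, and it changes the order so that the oxidation is run on neutral material. Buffered HF·pyridine removes only the silyl ether of 23 to give the allylic alcohol with both 2-(trimethylsilyl)ethyl esters F13. MnO2 in CH2Cl2 gives the enone diester F14, and the two 2-(trimethylsilyl)ethyl esters are then cleaved with tris(dimethylamino)sulfonium difluorotrimethylsilicate in DMF to give 25.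

## Further compounds

F1 | step 4 | 2-({[tert-butyl(dimethyl)silyl]oxy}methyl)prop-2-en-1-ol | C=C(CO)CO[Si](C)(C)C(C)(C)C
F2 | step 4 | 2-({[tert-butyl(dimethyl)silyl]oxy}methyl)prop-2-enal | C=C(C=O)CO[Si](C)(C)C(C)(C)C
F3 | step 4 | (1S,4R,8R)-8-({[tert-butyl(dimethyl)silyl]oxy}methyl)-4-hydroxy-5-methyl-3-oxo-2-oxabicyclo[2.2.2]oct-5-ene-8-carbaldehyde | O=C1O[C@@H]2C=C(C)[C@@]1(O)[C@](C=O)(CO[Si](C)(C)C(C)(C)C)C2
F4 | step 4 | 4-methylbenzenesulfonohydrazone of F3 | O=C1O[C@@H]2C=C(C)[C@@]1(O)[C@](/C=N/NS(=O)(=O)c1ccc(C)cc1)(CO[Si](C)(C)C(C)(C)C)C2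
F5 | step 4 | (1S,4R,8S)-8-({[tert-butyl(dimethyl)silyl]oxy}methyl)-4-hydroxy-5,8-dimethyl-2-oxabicyclo[2.2.2]oct-5-en-3-one | O=C1O[C@@H]2C=C(C)[C@@]1(O)[C@](C)(CO[Si](C)(C)C(C)(C)C)C2
F6 | step 3 | 2,5-dimethoxy-3-methyloxolane-2-carboxylic acid | OC(=O)C1(OC)OC(OC)CC1C
F7 | step 3 | 4-methyl-2-oxo-5,6-dihydro-2H-pyran-3,6-diyl diacetate | CC(=O)OC1CC(C)=C(OC(C)=O)C(=O)O1
F8 | step 3 | 4-methyl-2-oxo-2H-pyran-3-yl acetate | CC(=O)OC1=C(C)C=COC1=O
F9 | step 8 | (1R,4S,6S)-4-{[tert-butyl(dimethyl)silyl]oxy}-6-(hydroxymethyl)-1-[1-hydroxy-2-(trimethylsilyl)ethyl]-2,6-dimethylcyclohex-2-en-1-ol (both carbinol epimers) | CC1=C[C@@H](O[Si](C)(C)C(C)(C)C)C[C@@](C)(CO)[C@@]1(O)C(O)C[Si](C)(C)C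
F10 | step 17 | (1R,4S,6S)-4-{[tert-butyl(dimethyl)silyl]oxy}-1-ethynyl-6-(hydroxymethyl)-2,6-dimethylcyclohex-2-en-1-ol | CC1=C[C@@H](O[Si](C)(C)C(C)(C)C)C[C@@](C)(CO)[C@@]1(O)C#C
F11 | step 17 | 1-{[(1S,2R,5S)-5-{[tert-butyl(dimethyl)silyl]oxy}-2-ethynyl-2-hydroxy-1,3-dimethylcyclohex-3-en-1-yl]methyl} 5-[2-(trimethylsilyl)ethyl] (3S)-3-hydroxy-3-methylpentanedioate | CC1=C[C@@H](O[Si](C)(C)C(C)(C)C)C[C@@](C)(COC(=O)C[C@](C)(O)CC(=O)OCC[Si](C)(C)C)[C@@]1(O)C#C
F12 | step 17 | (E)-2-(tributylstannyl)ethenyl analogue of 19 | CC1=C[C@@H](O[Si](C)(C)C(C)(C)C)C[C@@](C)(COC(=O)C[C@](C)(O)CC(=O)OCC[Si](C)(C)C)[C@@]1(O)/C=C/[Sn](CCCC)(CCCC)CCCC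
F13 | step 19 | C4' alcohol of 23 with both 2-(trimethylsilyl)ethyl esters kept | CC1=C[C@@H](O)C[C@@](C)(COC(=O)C[C@](C)(O)CC(=O)OCC[Si](C)(C)C)[C@@]1(O)/C=C/C(C)=C\C(=O)OCC[Si](C)(C)C
F14 | step 19 | bis[2-(trimethylsilyl)ethyl] ester of 25 | CC1=CC(=O)C[C@@](C)(COC(=O)C[C@](C)(O)CC(=O)OCC[Si](C)(C)C)[C@@]1(O)/C=C/C(C)=C\C(=O)OCC[Si](C)(C)C
A1 | alternative 1 | (8S)-8-({[tert-butyl(dimethyl)silyl]oxy}methyl)-3,3,8,10-tetramethyl-1,5-dioxaspiro[5.5]undec-10-en-9-one | CC1=CC2(OCC(C)(C)CO2)C[C@@](C)(CO[Si](C)(C)C(C)(C)C)C1=O
A2 | alternative 1 | (8S,9S)-8-({[tert-butyl(dimethyl)silyl]oxy}methyl)-9-[(3Z)-5-hydroxy-3-methylpent-3-en-1-yn-1-yl]-3,3,8,10-tetramethyl-1,5-dioxaspiro[5.5]undec-10-en-9-ol | CC1=CC2(OCC(C)(C)CO2)C[C@@](C)(CO[Si](C)(C)C(C)(C)C)[C@@]1(O)C#C/C(C)=C\CO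
A3 | alternative 2 | 4-hydroxy-3,5-dimethyl-4-[(trimethylsilyl)ethynyl]cyclohexa-2,5-dien-1-one | CC1=CC(=O)C=C(C)C1(O)C#C[Si](C)(C)C
A4 | alternative 2 | cis-fused 2,2,3a,7-tetramethyl-7a-[(trimethylsilyl)ethynyl]-3,3a,4,7a-tetrahydro-1,2-benzoxasilol-5(2H)-one (racemic, one enantiomer drawn) | CC1=CC(=O)C[C@]2(C)C[Si](C)(C)O[C@]12C#C[Si](C)(C)C
A5 | alternative 3 | (2Z)-4-{[tert-butyl(dimethyl)silyl]oxy}-3-methylbut-2-en-1-yl 2-(benzyloxy)-3-methylbut-3-enoate | C=C(C)C(OCc1ccccc1)C(=O)OC/C=C(C)\CO[Si](C)(C)C(C)(C)C
A6 | alternative 3 | (2R,3S)-2-(benzyloxy)-3-({[tert-butyl(dimethyl)silyl]oxy}methyl)-3-methyl-2-(prop-1-en-2-yl)pent-4-enoic acid | C=C[C@@](C)(CO[Si](C)(C)C(C)(C)C)[C@@](C(C)=C)(OCc1ccccc1)C(=O)O
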